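C1 is the macrolactone C=O, C2 its CH2, C3 (O-bearing) and C4 (C-bearing) are the ring-fusion carbons, C6 the ketone, C9 the methyl carbinol, C11 the γ-lactone C=O, C12 the furyl-bearing CH, and C19 the side-chain carbinol.
Enabling feature: in the ten-membered ring (C1–C9 plus the C9 oxygen), the acyloxy carbon C3 lies β to the C1 ester carbonyl. C2–C3 is therefore an acetate-aldol bond that a C9 bromoacetate and a C3 aldehyde can form.
Retrosynthetic cuts, in order: O–C11 of the γ-lactone, C2–C3 of the macrolactone, the C9–O acyl bond, C3=O back to a vinyl group, then C4–C12 between a C3–C10 allylic carbonate and a furylacetic ester.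
Forward: the chain is joined at C4–C12, C9 is bromoacetylated, and the vinyl group is cleaved to the aldehyde. The ten-membered ring closes first and the five-membered lactone last.
Stereochemistry: C9 comes from (R)-γ-valerolactone and C19 from an enzymatic ketone reduction. C4 (iridium catalyst) and C12 (isothiourea catalyst) are set in one allylic alkylation, and C3 by 1,2-induction from C4 during ring closure.
Key step: step 16

Assumption: (R)-γ-valerolactone, allyl tert-butyl carbonate and methyl 2-(furan-2-yl)acetate are taken as catalogue chemicals.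
Assumption: the catalyst descriptors in step 11 follow the usual models (attack anti to the phenyl group of the isothiouronium enolate, attack anti to iridium at the substituted allyl terminus); each catalyst rules one centre on its own, so the mirror-image catalyst would be used if a model reaction showed the opposite sense.

Step 1
Reactants: 1 (R)-γ-valerolactone
Product: 2 (R)-4-hydroxy-N-methoxy-N-methylpentanamide
Conditions: MeNH(OMe)·HCl, i-PrMgCl, THF, −20 → 0 °C; aq NH4Cl
Reagents that add atoms: N,O-dimethylhydroxylamine hydrochloride, CNOC.Cl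
Why: Weinreb aminolysis with the chloromagnesium amide opens the lactone at the acyl C–O bond, so the purchased C9 stereocentre is not touched.

Step 2
Reactants: 2 (R)-4-hydroxy-N-methoxy-N-methylpentanamide
Product: 3 (R)-N-methoxy-N-methyl-4-(triethylsilyloxy)pentanamide
Conditions: Et3SiCl, imidazole, CH2Cl2, 0 °C
Reagents that add atoms: chlorotriethylsilane, CC[Si](Cl)(CC)CC
Why: Standard silylation stops relactonisation and places on C9 the one silyl ether that can later be removed beside the C19 TBS ether.

Step 3
Reactants: 3 (R)-N-methoxy-N-methyl-4-(triethylsilyloxy)pentanamide; 4 allylmagnesium bromide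
Product: 5 (R)-7-(triethylsilyloxy)oct-1-en-4-one
Conditions: THF, −78 → −20 °C; cold aq NH4Cl
Reagents that add atoms: none
Why: In this Weinreb ketone synthesis the chelated tetrahedral intermediate prevents over-addition, and the cold, nearly neutral quench keeps the alkene in the β,γ-position.

Step 4
Reactants: 5 (R)-7-(triethylsilyloxy)oct-1-en-4-one
Product: 6 (R)-2-allyl-2-[3-(triethylsilyloxy)butyl]-1,3-dioxolane
Conditions: (TMSOCH2)2, TMSOTf (5 mol %), CH2Cl2, −78 °C; pyridine quench
Reagents that add atoms: 1,2-bis(trimethylsilyloxy)ethane, C[Si](C)(C)OCCO[Si](C)(C)C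
Why: Noyori aprotic ketalisation needs no Brønsted acid or heat, so the TES ether survives and the alkene does not move into conjugation, and the dioxolane removes C6 as an electrophile for the later samarium enolate.

Step 5
Reactants: 6 (R)-2-allyl-2-[3-(triethylsilyloxy)butyl]-1,3-dioxolane; 7 allyl tert-butyl carbonate (3 equiv)
Product: 8 tert-butyl (E)-4-{2-[(R)-3-(triethylsilyloxy)butyl]-1,3-dioxolan-2-yl}but-2-en-1-yl carbonate
Conditions: Hoveyda–Grubbs II (5 mol %), CH2Cl2, 40 °C
Reagents that add atoms: none
Why: Olefin cross-metathesis of two unhindered terminal alkenes with one partner in excess, driven by loss of ethene, should favour the E-allylic carbonate that the iridium catalyst needs.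

Step 6
Reactants: 9 methyl 2-(furan-2-yl)acetate; 10 methyl vinyl ketone
Product: 11 methyl 2-[5-(3-oxobutyl)furan-2-yl]acetate
Conditions: AuCl3 (2 mol %), MeCN, 20 °C
Reagents that add atoms: none
Why: Friedel–Crafts-type conjugate addition (hydroarylation) of a 2-substituted furan to an enone takes place at the free, most nucleophilic C5 position.

Step 7
Reactants: 11 methyl 2-[5-(3-oxobutyl)furan-2-yl]acetate
Product: 12 methyl 2-{5-[(R)-3-hydroxybutyl]furan-2-yl}acetate
Conditions: (R)-selective alcohol dehydrogenase (Lactobacillus brevis type), NADP+ (cat.), i-PrOH, phosphate buffer pH 7, 30 °C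
Reagents that add atoms: none
Why: In this biocatalytic ketone reduction the anti-Prelog enzyme tells methyl from the long chain and should give the (R)-carbinol C19, a discrimination that chemical catalysts make poorly for dialkyl ketones.

Step 8
Reactants: 12 methyl 2-{5-[(R)-3-hydroxybutyl]furan-2-yl}acetate
Product: 13 methyl 2-{5-[(R)-3-(tert-butyldimethylsilyloxy)butyl]furan-2-yl}acetate
Conditions: TBSCl, imidazole, DMF, rt
Reagents that add atoms: tert-butyldimethylsilyl chloride, CC(C)(C)[Si](C)(C)Cl
Why: Standard silylation masks C19–OH so that the later active ester cannot acylate it, and the TBS ether outlasts the TES ether in step 13.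

Step 9
Reactants: 13 methyl 2-{5-[(R)-3-(tert-butyldimethylsilyloxy)butyl]furan-2-yl}acetate
Product: 14 2-{5-[(R)-3-(tert-butyldimethylsilyloxy)butyl]furan-2-yl}acetic acid
Conditions: LiOH·H2O, THF/H2O, rt; 1 M HCl to pH 4, 0 °C
Reagents that add atoms: lithium hydroxide, [Li+].[OH-]
Why: Saponification of an unhindered methyl ester leaves the secondary TBS ether and the furan intact.

Step 10
Reactants: 14 2-{5-[(R)-3-(tert-butyldimethylsilyloxy)butyl]furan-2-yl}acetic acid
Product: 15 pentafluorophenyl 2-{5-[(R)-3-(tert-butyldimethylsilyloxy)butyl]furan-2-yl}acetate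
Conditions: C6F5OH, DCC, CH2Cl2, 0 °C → rt
Reagents that add atoms: pentafluorophenol, Oc1c(F)c(F)c(F)c(F)c1F
Why: Carbodiimide coupling gives the aryl ester whose phenoxide is both the leaving group and the turnover agent of the Lewis-base catalysis in step 11.

Step 11
Reactants: 8 tert-butyl (E)-4-{2-[(R)-3-(triethylsilyloxy)butyl]-1,3-dioxolan-2-yl}but-2-en-1-yl carbonate; 15 pentafluorophenyl 2-{5-[(R)-3-(tert-butyldimethylsilyloxy)butyl]furan-2-yl}acetate
Product: 18 (2S,3R)-2-{5-[(R)-3-(tert-butyldimethylsilyloxy)butyl]furan-2-yl}-3-({2-[(R)-3-(triethylsilyloxy)butyl]-1,3-dioxolan-2-yl}methyl)pent-4-enoic acid, via pentafluorophenyl ester 16 (not isolated), via peroxy acid 17 (not isolated)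
Conditions: cyclometallated [Ir(cod)(κ2-L)(C2H4)] (4 mol %; L = (Sa,S,S)-BINOL bis(1-phenylethyl)amine phosphoramidite), (S)-benzotetramisole (10 mol %), THF, 5 °C; then LiOH, H2O2, THF/H2O, 0 °C; Na2SO3; 1 M HCl to pH 4, 0 °C
Reagents that add atoms: hydrogen peroxide, OO
Why: In this synergistic iridium/isothiourea allylic alkylation of an aryl acetic active ester, the isothiourea turns 15 into a Z-configured C1-ammonium enolate whose single open face sets C12 (S), the iridium complex ionises 8 and directs attack to the substituted allyl terminus anti to the metal to set C4 (R, branched product), phenoxide rebound releases 16, the independence of the two catalysts gives access to the C4/C12 relation of the all-cis lactone that closed Michael or Claisen transition states disfavour, and weakly basic but strongly nucleophilic LiOOH then cleaves the active ester faster than it can enolise.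

Step 12
Reactants: 18 the (2S,3R)-pent-4-enoic acid of step 11
Product: 19 tert-butyl (2S,3R)-2-{5-[(R)-3-(tert-butyldimethylsilyloxy)butyl]furan-2-yl}-3-({2-[(R)-3-(triethylsilyloxy)butyl]-1,3-dioxolan-2-yl}methyl)pent-4-enoate
Conditions: O-tert-butyl-N,N'-diisopropylisourea, CH2Cl2, rt
Reagents that add atoms: O-tert-butyl-N,N'-diisopropylisourea, CC(C)NC(=NC(C)C)OC(C)(C)C
Why: Isourea esterification transfers the tert-butyl group to the carboxylate under neutral conditions, so neither the dioxolane nor the silyl ethers nor the C12 centre is at risk.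

Step 13
Reactants: 19 the tert-butyl (2S,3R)-pent-4-enoate with C9 OTES
Product: 20 tert-butyl (2S,3R)-2-{5-[(R)-3-(tert-butyldimethylsilyloxy)butyl]furan-2-yl}-3-({2-[(R)-3-hydroxybutyl]-1,3-dioxolan-2-yl}methyl)pent-4-enoate
Conditions: HF·pyridine, excess pyridine, THF, 0 °C
Reagents that add atoms: none
Why: Selective desilylation works because a secondary TES ether is cleaved far faster than a secondary TBS ether, and the pyridine buffer prevents acid-catalysed exchange between the freed C9 hydroxyl and the C6 dioxolane.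

Step 14
Reactants: 20 the C9 alcohol of step 13; 21 bromoacetyl bromide
Product: 22 tert-butyl (2S,3R)-3-({2-[(R)-3-(2-bromoacetoxy)butyl]-1,3-dioxolan-2-yl}methyl)-2-{5-[(R)-3-(tert-butyldimethylsilyloxy)butyl]furan-2-yl}pent-4-enoate
Conditions: pyridine, CH2Cl2, −20 °C
Reagents that add atoms: none
Why: O-acylation of the only free hydroxyl with an acid bromide proceeds with retention at C9, and pyridine is too weak a base to enolise the tert-butyl ester at C12.

Step 15
Reactants: 22 the C9 bromoacetate with C4 vinyl group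
Product: 24 tert-butyl (2S,3S)-3-({2-[(R)-3-(2-bromoacetoxy)butyl]-1,3-dioxolan-2-yl}methyl)-2-{5-[(R)-3-(tert-butyldimethylsilyloxy)butyl]furan-2-yl}-4-oxobutanoate (open-chain C3 aldehyde C9 bromoacetate), via vicinal diol 23 (not isolated)
Conditions: OsO4 (2 mol %), NaIO4 (4 equiv), 2,6-lutidine, dioxane/H2O 3:1, rt
Reagents that add atoms: osmium tetroxide, O=[Os](=O)(=O)=O; sodium periodate, [Na+].[O-]I(=O)(=O)=O
Why: Lemieux–Johnson cleavage attacks the terminal alkene in preference to the aromatic furan and frees the C3 aldehyde last and under near-neutral conditions, which spares the acid-labile dioxolane, both esters and the epimerisable C4 (its descriptor changes from R to S only through the CIP priority switch), while hindered lutidine is not alkylated by the bromoacetate.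

Step 16
Reactants: 24 the open-chain C3 aldehyde C9 bromoacetate
Product: 26 ten-membered (3S,4S,9R,12S,19R)-3-hydroxy lactone bearing C6 dioxolane/C11 tert-butyl ester/C19 OTBS, via samarium enolate 25 (not isolated)
Conditions: SmI2 (3 equiv, 0.1 M), THF, −78 → −20 °C, 24 added by syringe pump over 6 h (final 2 mM); sat. aq NH4Cl
Reagents that add atoms: none
Why: Two single-electron transfers from SmI2 cleave the C–Br bond and give samarium(III) enolate 25, whose oxophilic metal also binds the C3 aldehyde, so that C2 adds to C3 through a metal-templated cyclic aldol transition state; this is an intramolecular samarium Reformatsky reaction, and the closest known type is the SmI2 cyclisation of ω-(bromoacetoxy) aldehydes to medium and large β-hydroxy lactones. The ten-membered lactone (C1–C9 and the ring oxygen) closes in a 10-(enolendo)-exo-trig mode, and slow addition keeps the enolate dilute enough to suppress intermolecular aldol addition. The new C3 carbinol is controlled by C4: the tether holds C5 gauche to the incoming C2, and the Felkin–Anh rotamer with the bulky C12 branch anti to the forming bond should be preferred, which exposes the Si face of the aldehyde and gives 3S, with the hydroxyl syn to the C5 arm as the cis ring fusion requires. Chemoselectivity rests on the much faster reduction of the α-bromo ester than of the aldehyde at low temperature, and on the C6 dioxolane, which blocks the kinetically easier seven-membered closure onto a ketone. The tert-butyl ester is too hindered to be attacked by the samarium alkoxide, so the γ-lactone cannot form yet. No proton source is present, and the weakly basic samarium species should leave C4 and C12 unepimerised.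

Step 17
Reactants: 26 the ten-membered 3-hydroxy lactone
Product: 28 cordycicadin B, via seco hydroxy acid 27 (not isolated)
Conditions: TFA/CH2Cl2/H2O 4:8:1, 0 °C → rt; toluene azeotrope
Reagents that add atoms: water, O
Why: Acidolysis cleaves the tert-butyl ester (loss of isobutene), the dioxolane and the silyl ether, the freed C11 acid 27 closes onto the adjacent C3 hydroxyl by 5-exo-trig lactonisation with retention at C3, and the absence of base leaves the labile C12 centre, cis to both ring arms, untouched.

Compound list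
1 | (R)-γ-valerolactone, (5R)-5-methyloxolan-2-one | C[C@@H]1CCC(=O)O1 | starting material
2 | (R)-4-hydroxy-N-methoxy-N-methylpentanamide | C[C@@H](O)CCC(=O)N(C)OC | intermediate
3 | (R)-N-methoxy-N-methyl-4-(triethylsilyloxy)pentanamide | C[C@H](CCC(=O)N(C)OC)O[Si](CC)(CC)CC | intermediate
4 | allylmagnesium bromide | C=CC[Mg]Br | starting material
5 | (R)-7-(triethylsilyloxy)oct-1-en-4-one | C[C@H](CCC(=O)CC=C)O[Si](CC)(CC)CC | intermediate
6 | (R)-2-allyl-2-[3-(triethylsilyloxy)butyl]-1,3-dioxolane | C[C@H](CCC1(CC=C)OCCO1)O[Si](CC)(CC)CC | intermediate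
7 | allyl tert-butyl carbonate | C=CCOC(=O)OC(C)(C)C | starting material
8 | tert-butyl (E)-4-{2-[(R)-3-(triethylsilyloxy)butyl]-1,3-dioxolan-2-yl}but-2-en-1-yl carbonate | C[C@H](CCC1(C/C=C/COC(=O)OC(C)(C)C)OCCO1)O[Si](CC)(CC)CC | intermediate
9 | methyl 2-(furan-2-yl)acetate | COC(=O)Cc1ccco1 | starting material
10 | methyl vinyl ketone | C=CC(C)=O | starting material
11 | methyl 2-[5-(3-oxobutyl)furan-2-yl]acetate | COC(=O)Cc1ccc(CCC(C)=O)o1 | intermediate
12 | methyl 2-{5-[(R)-3-hydroxybutyl]furan-2-yl}acetate | COC(=O)Cc1ccc(CC[C@@H](C)O)o1 | intermediate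
13 | methyl 2-{5-[(R)-3-(tert-butyldimethylsilyloxy)butyl]furan-2-yl}acetate | COC(=O)Cc1ccc(CC[C@@H](C)O[Si](C)(C)C(C)(C)C)o1 | intermediate
14 | 2-{5-[(R)-3-(tert-butyldimethylsilyloxy)butyl]furan-2-yl}acetic acid | OC(=O)Cc1ccc(CC[C@@H](C)O[Si](C)(C)C(C)(C)C)o1 | intermediate
15 | pentafluorophenyl 2-{5-[(R)-3-(tert-butyldimethylsilyloxy)butyl]furan-2-yl}acetate | O=C(Cc1ccc(CC[C@@H](C)O[Si](C)(C)C(C)(C)C)o1)Oc1c(F)c(F)c(F)c(F)c1F | intermediate
16 | pentafluorophenyl (2S,3R)-pent-4-enoate, branched allylation product (C4 R, C12 S; C9 OTES, C6 dioxolane, C19 OTBS), not isolated | C[C@H](CCC1(OCCO1)C[C@H](C=C)[C@@H](c2ccc(CC[C@@H](C)O[Si](C)(C)C(C)(C)C)o2)C(=O)Oc3c(F)c(F)c(F)c(F)c3F)O[Si](CC)(CC)CC | intermediate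
17 | corresponding (2S,3R)-pent-4-eneperoxoic acid, not isolated | C[C@H](CCC1(OCCO1)C[C@H](C=C)[C@@H](c2ccc(CC[C@@H](C)O[Si](C)(C)C(C)(C)C)o2)C(=O)OO)O[Si](CC)(CC)CC | intermediate
18 | (2S,3R)-2-{5-[(R)-3-(tert-butyldimethylsilyloxy)butyl]furan-2-yl}-3-({2-[(R)-3-(triethylsilyloxy)butyl]-1,3-dioxolan-2-yl}methyl)pent-4-enoic acid | C[C@H](CCC1(OCCO1)C[C@H](C=C)[C@@H](c2ccc(CC[C@@H](C)O[Si](C)(C)C(C)(C)C)o2)C(=O)O)O[Si](CC)(CC)CC | intermediate
19 | tert-butyl ester of 18 | C[C@H](CCC1(OCCO1)C[C@H](C=C)[C@@H](c2ccc(CC[C@@H](C)O[Si](C)(C)C(C)(C)C)o2)C(=O)OC(C)(C)C)O[Si](CC)(CC)CC | intermediate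
20 | C9 alcohol, tert-butyl (2S,3R)-2-{furyl}-3-({2-[(R)-3-hydroxybutyl]-1,3-dioxolan-2-yl}methyl)pent-4-enoate | C[C@H](CCC1(OCCO1)C[C@H](C=C)[C@@H](c2ccc(CC[C@@H](C)O[Si](C)(C)C(C)(C)C)o2)C(=O)OC(C)(C)C)O | intermediate
21 | bromoacetyl bromide | O=C(Br)CBr | starting material
22 | C9 bromoacetate of 20 (C4 vinyl) | C[C@H](CCC1(OCCO1)C[C@H](C=C)[C@@H](c2ccc(CC[C@@H](C)O[Si](C)(C)C(C)(C)C)o2)C(=O)OC(C)(C)C)OC(=O)CBr | intermediate
23 | vicinal diol from 22 (epimers at the new carbinol), not isolated | C[C@H](CCC1(OCCO1)C[C@H](C(O)CO)[C@@H](c2ccc(CC[C@@H](C)O[Si](C)(C)C(C)(C)C)o2)C(=O)OC(C)(C)C)OC(=O)CBr | intermediate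
24 | open-chain C3 aldehyde C9 bromoacetate (4S,9R,12S,19R; C6 dioxolane, C11 tert-butyl ester, C19 OTBS) | C[C@H](CCC1(OCCO1)C[C@H](C=O)[C@@H](c2ccc(CC[C@@H](C)O[Si](C)(C)C(C)(C)C)o2)C(=O)OC(C)(C)C)OC(=O)CBr | intermediate
25 | samarium(III) enolate of the C9 acetate, not isolated | C[C@H](CCC1(OCCO1)C[C@H](C=O)[C@@H](c2ccc(CC[C@@H](C)O[Si](C)(C)C(C)(C)C)o2)C(=O)OC(C)(C)C)OC(=C)O[Sm](I)I | intermediate
26 | ten-membered (3S,4S,9R,12S,19R)-3-hydroxy lactone (C6 dioxolane, C11 tert-butyl ester, C19 OTBS) | C[C@@H]1CCC3(OCCO3)C[C@H]([C@H](CC(=O)O1)O)[C@@H](c1ccc(CC[C@@H](C)O[Si](C)(C)C(C)(C)C)o1)C(=O)OC(C)(C)C | intermediate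
27 | fully deprotected seco hydroxy acid (C3 OH, C11 CO2H, C6 ketone, C19 OH), not isolated | C[C@@H]1CCC(=O)C[C@H]([C@H](CC(=O)O1)O)[C@@H](c1ccc(CC[C@@H](C)O)o1)C(=O)O | intermediate
28 | cordycicadin B (3S,4S,9R,12S,19R) | C[C@@H]1CCC(=O)C[C@@H]2[C@H](CC(=O)O1)OC(=O)[C@@H]2c1ccc(CC[C@@H](C)O)o1 | target

Total step count: 17. Longest linear sequence: 12 steps (steps 1–5 and 11–17).

Steps most likely to fail

Step 11. The bulky ammonium enolate may capture the alkyl-substituted, neopentyl-like allyl–iridium species too slowly. Linear substitution, low conversion, or enolisation of the activated ester with loss of C12 integrity could then take over.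
The fallback sets out from 14 and 8 and returns at 19, and it uncouples the control of the two centres.
- Acid 14 is esterified with the isourea of step 12 to tert-butyl furylacetate F1, which LiHMDS/TMSCl converts into silyl ketene acetal F2.
- F2 serves as a small, preformed nucleophile in the iridium-catalysed allylic substitution of 8. The metal alone sets C4, and the tert-butoxide released from the carbonate desilylates F2.
- C12 then forms without control. Compound 19 is separated by chromatography from its C12 epimer F3, and F3 is re-equilibrated with catalytic KOt-Bu in t-BuOH/THF and separated again.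

Step 16. Protonation of the samarium enolate, intermolecular aldol addition, or attack on the wrong aldehyde face may outrun closure of the strained ring.
The fallback sets out from 19 and returns at 26. It makes C2–C3 intermolecularly and closes the ring at the ester bond.
- OsO4/NaIO4 converts 19 by way of vicinal diol F4 into aldehyde F5.
- The lithium enolate of methyl acetate (LDA, THF, −78 °C) adds under the same Felkin–Anh control by C4 to give β-hydroxy methyl ester F6.
- Me3SnOH gives carboxylic acid F7, and buffered HF·pyridine removes the TES group to give seco acid F8.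
- Shiina macrolactonisation (MNBA, DMAP, high dilution) then forms the C9–O–C1 bond and delivers 26.

Step 17. The strong acid may protonate, open or tert-butylate the 2,5-dialkylfuran. It may also dehydrate the β-hydroxy lactone before lactonisation, or let C12 drift.
The fallback sets out from 26 and returns at 28, and it stages the endgame.
- Catalytic PPTS in toluene at 80 °C induces intramolecular transesterification to protected bicyclic lactone F9 with loss of tert-butanol. The dioxolane and TBS ether stay in place.
- At this stage C12 can be reset. One equivalent of LiHMDS (THF, −78 °C) removes only the most acidic C12–H to give lithium enolate F10.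
- A bulky phenol (2,6-di-tert-butyl-4-methylphenol) protonates F10 from the face opposite the ten-membered ring, which returns F9 with the furyl group cis to both ring arms.
- Dilute aqueous HF in MeCN then removes the silyl ether and the dioxolane to give 28.

Further compounds
F1 | step 11 | tert-butyl 2-{5-[(R)-3-(tert-butyldimethylsilyloxy)butyl]furan-2-yl}acetate | CC(C)(C)OC(=O)Cc1ccc(CC[C@@H](C)O[Si](C)(C)C(C)(C)C)o1
F2 | step 11 | trimethylsilyl ketene acetal of F1 | CC(C)(C)OC(O[Si](C)(C)C)=Cc1ccc(CC[C@@H](C)O[Si](C)(C)C(C)(C)C)o1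
F3 | step 11 | C12 epimer of 19, tert-butyl (2R,3R)-pent-4-enoate | C[C@H](CCC1(OCCO1)C[C@H](C=C)[C@H](c2ccc(CC[C@@H](C)O[Si](C)(C)C(C)(C)C)o2)C(=O)OC(C)(C)C)O[Si](CC)(CC)CC
F4 | step 16 | vicinal diol from 19 (epimers at the new carbinol) | C[C@H](CCC1(OCCO1)C[C@H](C(O)CO)[C@@H](c2ccc(CC[C@@H](C)O[Si](C)(C)C(C)(C)C)o2)C(=O)OC(C)(C)C)O[Si](CC)(CC)CC
F5 | step 16 | C3 aldehyde with C9 OTES | C[C@H](CCC1(OCCO1)C[C@H](C=O)[C@@H](c2ccc(CC[C@@H](C)O[Si](C)(C)C(C)(C)C)o2)C(=O)OC(C)(C)C)O[Si](CC)(CC)CC
F6 | step 16 | (3S)-β-hydroxy methyl ester (C1 CO2Me, C9 OTES) | C[C@H](CCC1(OCCO1)C[C@H]([C@H](CC(=O)OC)O)[C@@H](c2ccc(CC[C@@H](C)O[Si](C)(C)C(C)(C)C)o2)C(=O)OC(C)(C)C)O[Si](CC)(CC)CC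
F7 | step 16 | (3S)-β-hydroxy acid (C1 CO2H, C9 OTES) | C[C@H](CCC1(OCCO1)C[C@H]([C@H](CC(=O)O)O)[C@@H](c2ccc(CC[C@@H](C)O[Si](C)(C)C(C)(C)C)o2)C(=O)OC(C)(C)C)O[Si](CC)(CC)CC
F8 | step 16 | seco acid (C1 CO2H, C3 OH, C9 OH) | C[C@H](CCC1(OCCO1)C[C@H]([C@H](CC(=O)O)O)[C@@H](c2ccc(CC[C@@H](C)O[Si](C)(C)C(C)(C)C)o2)C(=O)OC(C)(C)C)O
F9 | step 17 | protected bicyclic lactone (C6 dioxolane, C19 OTBS) | C[C@@H]1CCC3(OCCO3)C[C@@H]2[C@H](CC(=O)O1)OC(=O)[C@@H]2c1ccc(CC[C@@H](C)O[Si](C)(C)C(C)(C)C)o1
F10 | step 17 | lithium enolate of F9 (C11–C12) | C[C@@H]1CCC3(OCCO3)C[C@@H]2[C@H](CC(=O)O1)OC(O[Li])=C2c1ccc(CC[C@@H](C)O[Si](C)(C)C(C)(C)C)o1
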